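## The problem

Target **24** is a trans-fused bicyclo[5.3.0]decene. The locants used throughout are C1 (CH–O-angeloyl), C2=C3(CH3), C4 (CH2), C5 (CH–O-veratroyl), C6 (ring-fusion CH), C7 (ring-fusion C–CH3), C8 and C9 (CH2), and C10 (C(OH)(i-Pr)). The seven-membered ring is C1–C7 and the five-membered ring is C6–C10. With these locants the configuration is 1R,5S,6S,7S,10R: H-6 and the C7 methyl are anti (trans fusion), both ester oxygens lie on the face of H-6, and the C10 hydroxyl lies on the face of the C7 methyl. The hard part is the contiguous array C5–C6–C7–C10, in which a quaternary carbon (C7) sits next to a tertiary one (C6) that is flanked by a secondary and a tertiary carbinol. C7 can direct C6, and C6 can direct both C5 and C10. C1, on the far side of the quaternary centre, has no dependable internal control and needs a reagent. The angelate isomerises readily to the tiglate, the veratrate cannot pass through organometallic steps, the C1 ester is allylic, and the C10 tertiary alcohol must be spared strong acid. The enabling feature is that C7 and C6 are the β- and α-carbons of a cyclopentanone whose carbonyl is C10. The C7 methyl can therefore arrive by conjugate addition, and the resulting enolate can form C6–C5 with an aldehyde whose oxygen becomes the C5 oxygen.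

## Retrosynthesis

**Ester bonds (24 ⇒ 22 + 23; 22 ⇒ 21 ⇒ 18 + 19 via 20).** The two acyl C–O bonds are cut first. After ring closure the C1 hydroxyl of **18** is free and C5 is still silylated, so the angelate goes on first and the veratrate last. This order needs no extra protecting-group step and no selectivity between the two secondary hydroxyls. The forward steps must acylate a hindered allylic alcohol without Z to E isomerisation, and the C10 hydroxyl must stay untouched, which its tertiary, isopropyl-flanked position ensures.

**C2=C3 (18 ⇒ 17).** Ring-closing metathesis opens the seven-membered ring to a monocyclic diene. This cut is preferred to C1–C2 or C3–C4 because both alkenes are terminal, come from trivial reagents, and need no alkene-geometry control since the ring enforces the cis double bond. The forward step must close a trisubstituted cycloheptene trans-fused to the cyclopentane.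

**C1 carbinol and C1–C2 (17 ⇒ 16 ⇒ 15 ⇒ 14).** C1–C2 is made by adding a vinyl nucleophile to the neopentyl aldehyde **14**. A Felkin–Anh analysis with C6 as the large group predicts that this addition favours the wrong C1 epimer. The mixture **15** is therefore oxidised to enone **16**, and C1 is set by oxazaborolidine-catalysed reduction to **17**. In the reduction the roles of hydrogen and vinyl are exchanged, so substrate and reagent preference should coincide. The price is two extra steps.

**C10–isopropyl and redox adjustment (14 ⇒ 13 ⇒ 12 ⇒ 11).** The aldehyde comes from the primary silyl ether by selective desilylation and oxidation. The tertiary carbinol comes from ketone **11** and an isopropyl nucleophile. The branch on C6 shields one face of the C10 carbonyl, so addition anti to it gives 10R. The forward step needs a non-basic, non-reducing organometallic.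

**Key disconnection (11 ⇒ 10 ⇒ 5 + 8 + 7 via 9).** Cutting C7–CH3 and C6–C5 reduces aldol **10** to the achiral enone **5**, trimethylaluminium **8** and aldehyde **7**. No other cut removes three stereocentres and returns to achiral materials in one operation. The forward reaction must select the enone face for methyl transfer, attack the enolate face anti to the larger C7 substituent, and give the anti aldol. The C1 oxygen is carried as a triethylsilyl ether, not an acetal-type ether. It is bulkier, it does not bind aluminium (a bound metal would deliver the aldehyde to the wrong face), and it can be removed beside the C5 silyl ether.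

**Building blocks (5 ⇒ 4 ⇒ 2 + 3; 2 ⇒ 1; 7 ⇒ 6).** The silyl ether cannot be introduced as an α-silyloxy organolithium, which would rearrange. The hydroxymethyl group is therefore attached by Stille coupling of stannane **3** with bromoenone **2**, which comes from dione **1**. Aldehyde **7** comes from alcohol **6** by a non-basic oxidation that does not isomerise the alkene.

## Roads not taken

Alternative 1: The last C–C bond cut is C1–C2. In the forward sense the iodo aldehyde A2 is treated with CrCl2 and catalytic NiCl2 (Nozaki–Hiyama–Kishi); the (Z)-iodoalkene becomes an alkenylchromium that adds to the C1 aldehyde and closes the ring to A1, one angeloylation with **19** short of **24**. Its merits are real: ring closure and the C1 carbinol arrive in one step, esters and the free tertiary alcohol are tolerated, and the veratrate is already in place. The end game is three to four steps shorter than the vinyl addition, oxidation, reduction and metathesis sequence used here. Its weak points are threefold. The C1 configuration would be decided by the conformation of the closing seven-membered ring and cannot be predicted. Correcting it on the ring is unattractive, because hydride delivery to a C1 ketone is expected anti to the angular methyl, which gives the wrong epimer. A2 also needs a stereodefined trisubstituted (Z)-iodoalkene carried through the construction of C5–C7 and C10, and several equivalents of divalent chromium at high dilution. Most importantly it does not say how the C5/C6/C7/C10 array is made. The plan adopted here offers reagent control at C1, a catalytic ring closure with an alkene that has no geometry, and a key step that builds the stereochemical core.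

Alternative 2: Retrosynthetically the ring-fusion bond C6–C7 is exchanged for C5–C7, so that the hydroazulene becomes a cis-decalin derived from (S)-Wieland–Miescher ketone A5. In the forward sense Et3Al converts the tertiary C5 hydroxyl of hydroxy mesylate A4 into an aluminium alkoxide; C7 migrates from C5 to C6 with loss of mesylate and gives the hydroazulenone A3. This road is better than the chosen one in two respects. The quaternary centre comes enantiopure from a cheap organocatalytic annulation, and the trans fusion is set stereospecifically by inversion at C6, with no facial-selectivity question. Its weakness for this target is what A3 lacks. C3 carries neither the methyl group nor the double bond, C5 is a ketone that must be reduced selectively, and C1 is a masked ketone. Installing the 3-methyl-2-ene unit from a C1 ketone takes an enone formation, a methyl conjugate addition and a second dehydrogenation before either ester can be attached. A4 in turn requires a face-selective isopropyl addition and dihydroxylation. The chosen plan accepts a less certain stereochemical step. In return it reaches **18** with every carbon, the alkene and both oxygens at the correct oxidation level.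

Alternative 3: The cut is C9–C10. In the forward sense the aldehyde C–H of pentenal A7 adds across its vinyl group under a cationic rhodium diphosphine catalyst such as [Rh(dppe)]ClO4 (intramolecular hydroacylation) and gives cyclopentanone A6. The step is catalytic and atom-economical, needs no pyrophoric organoaluminium, and leaves the C6 and C7 configurations untouched. If A7 is made by a stereospecific acyclic process, the trans relationship is safer than in the chosen plan. The difficulty is moved, not removed. A7 already contains the vicinal quaternary and tertiary centres, its formyl-bearing C6 is epimerisable, and decarbonylation competes. A6 also carries C5 only as a protected hydroxymethyl group, so the C4–C5 bond and the C5 stereocentre still have to be made by a separate stereoselective addition. The chosen key step forms C6–C5, sets C5, and starts from an achiral enone, which makes it the more convergent route.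

Key step: step 5

Remark on the chemistry: the antipode of the phosphoramidite ligand that gives 7S in step 5 has to be identified on the first run. Both antipodes are available, and the route is written for the one that gives **10** as drawn.

## Route

Step 1
Reactants: 1 cyclopentane-1,3-dione
Product: 2 3-bromocyclopent-2-en-1-one
Conditions: Ph3PBr2, Et3N, CH2Cl2, 0 °C to rt
Reagents that add atoms: dibromotriphenylphosphorane, BrP(Br)(c1ccccc1)(c1ccccc1)c1ccccc1
Why: Deoxybromination of a vinylogous acid: the enol oxygen attacks phosphorus and bromide displaces it at C3 by addition–elimination, a standard way to β-bromo enones.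

Step 2
Reactants: 2 3-bromocyclopent-2-en-1-one, 3 (tributylstannyl)methanol
Product: 4 3-(hydroxymethyl)cyclopent-2-en-1-one
Conditions: Pd(PPh3)4 (cat.), 1,4-dioxane, 90 °C
Reagents that add atoms: none
Why: Stille coupling: zerovalent palladium inserts readily into the β-bromo enone and the hydroxymethyl group is transferred from tin in preference to butyl, a known hydroxymethylation of alkenyl and aryl halides.

Step 3
Reactants: 4 3-(hydroxymethyl)cyclopent-2-en-1-one
Product: 5 3-[(triethylsilyloxy)methyl]cyclopent-2-en-1-one
Conditions: Et3SiCl, imidazole, CH2Cl2, 0 °C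
Reagents that add atoms: chlorotriethylsilane, CC[Si](Cl)(CC)CC
Why: Routine silylation of a primary alcohol; the triethylsilyl ether does not bind aluminium, is larger than methyl at C7, and can later be cleaved beside a secondary tert-butyldimethylsilyl ether.

Step 4
Reactants: 6 3-methylbut-3-en-1-ol
Product: 7 3-methylbut-3-enal
Conditions: Dess–Martin periodinane, CH2Cl2, 0 °C to rt; filtered and used at once as a titrated solution
Reagents that add atoms: none
Why: Dess–Martin oxidation is amine-free, so the β,γ-unsaturated aldehyde is not drawn into conjugation as it would be under base-mediated oxidations.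

Step 5
Reactants: 5 3-[(triethylsilyloxy)methyl]cyclopent-2-en-1-one, 8 trimethylaluminium, 7 3-methylbut-3-enal
Product: 10 (2S,3S)-2-[(1S)-1-hydroxy-3-methylbut-3-en-1-yl]-3-methyl-3-[(triethylsilyloxy)methyl]cyclopentan-1-one, via dimethylaluminium enolate 9 (not isolated)
Conditions: Cu(OTf)2 (cat.), chiral binaphthol-derived bis(1-phenylethyl)phosphoramidite (cat.), Et2O, −30 °C; then 7, −78 to −40 °C; aq. Rochelle salt
Reagents that add atoms: none
Why: Me3Al reduces Cu(OTf)2 to a chiral monovalent methylcopper–phosphoramidite species that binds the enone, adds at C7 to a trivalent copper intermediate and eliminates reductively, giving the C7–CH3 bond and dimethylaluminium enolate 9, which then adds through C6 to aldehyde 7. The closest known reaction type is the copper-catalysed asymmetric conjugate addition of trialkylaluminium reagents to β-substituted cycloalkenones with aldehyde trapping of the aluminium enolate, the three-component conjugate addition–aldol coupling on a cyclopentenone. No ring is closed; two skeletal bonds (C7–CH3 and C6–C5) and three stereocentres are formed. C7 (S) is set by the ligand, which selects the enone face for methyl transfer. C6 (S) follows from approach of 7 to the enolate face anti to the larger C7 substituent, CH2OSiEt3 against CH3, which gives the 2,3-trans relationship that becomes the trans ring fusion. C5 (S) follows from the closed six-membered Zimmerman–Traxler transition state of the ring-locked (E)-enolate with the aldehyde chain equatorial, which is the anti aldol. The step needs 1,4- over 1,2-methyl transfer, secured by copper catalysis at low temperature; aldol trapping faster than methyl transfer from residual Me3Al to 7 or isomerisation of 7, secured by excess 7 at −78 °C; and no chelation of aluminium by the C1 oxygen, secured by the silyl ether.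

Step 6
Reactants: 10 (2S,3S)-2-[(1S)-1-hydroxy-3-methylbut-3-en-1-yl]-3-methyl-3-[(triethylsilyloxy)methyl]cyclopentan-1-one
Product: 11 (2S,3S)-2-[(1S)-1-(tert-butyldimethylsilyloxy)-3-methylbut-3-en-1-yl]-3-methyl-3-[(triethylsilyloxy)methyl]cyclopentan-1-one
Conditions: TBSOTf, 2,6-lutidine, CH2Cl2, −78 °C
Reagents that add atoms: tert-butyldimethylsilyl trifluoromethanesulfonate, CC(C)(C)[Si](C)(C)OS(=O)(=O)C(F)(F)F
Why: Silyl triflate with a hindered base caps the aldol hydroxyl at −78 °C faster than retro-aldol or β-elimination can occur; the robust secondary silyl ether carries C5 through the later oxidations.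

Step 7
Reactants: 11 (2S,3S)-2-[(1S)-1-(tert-butyldimethylsilyloxy)-3-methylbut-3-en-1-yl]-3-methyl-3-[(triethylsilyloxy)methyl]cyclopentan-1-one
Product: 12 (1R,2S,3S)-2-[(1S)-1-(tert-butyldimethylsilyloxy)-3-methylbut-3-en-1-yl]-3-methyl-1-(propan-2-yl)-3-[(triethylsilyloxy)methyl]cyclopentan-1-ol
Conditions: i-PrMgCl, anhydrous CeCl3, THF, −78 °C
Reagents that add atoms: isopropylmagnesium chloride, CC(C)[Mg]Cl
Why: Organocerium (Imamoto-type) addition: the weakly basic isopropylcerium reagent adds to the hindered, enolisable ketone without enolising or reducing it. It approaches C10 on the face of H-6, anti to the bulky C5 side chain on the adjacent carbon, which sets 10R with the hydroxyl cis to the C5 branch and the C7 methyl.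

Step 8
Reactants: 12 (1R,2S,3S)-2-[(1S)-1-(tert-butyldimethylsilyloxy)-3-methylbut-3-en-1-yl]-3-methyl-1-(propan-2-yl)-3-[(triethylsilyloxy)methyl]cyclopentan-1-ol
Product: 13 (1R,2S,3S)-2-[(1S)-1-(tert-butyldimethylsilyloxy)-3-methylbut-3-en-1-yl]-3-(hydroxymethyl)-3-methyl-1-(propan-2-yl)cyclopentan-1-ol
Conditions: PPTS (cat.), MeOH/CH2Cl2, 0 °C
Reagents that add atoms: none
Why: Mild acid-catalysed methanolysis removes a primary triethylsilyl ether far faster than a hindered secondary tert-butyldimethylsilyl ether, and the tertiary alcohol does not ionise under these conditions.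

Step 9
Reactants: 13 (1R,2S,3S)-2-[(1S)-1-(tert-butyldimethylsilyloxy)-3-methylbut-3-en-1-yl]-3-(hydroxymethyl)-3-methyl-1-(propan-2-yl)cyclopentan-1-ol
Product: 14 (1S,2S,3R)-2-[(1S)-1-(tert-butyldimethylsilyloxy)-3-methylbut-3-en-1-yl]-3-hydroxy-1-methyl-3-(propan-2-yl)cyclopentane-1-carbaldehyde
Conditions: Dess–Martin periodinane, CH2Cl2, rt
Reagents that add atoms: none
Why: Dess–Martin oxidation of the neopentyl primary alcohol; the tertiary C10 hydroxyl is inert and, being trans to the formyl group across the ring, cannot close a lactol.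

Step 10
Reactants: 14 (1S,2S,3R)-2-[(1S)-1-(tert-butyldimethylsilyloxy)-3-methylbut-3-en-1-yl]-3-hydroxy-1-methyl-3-(propan-2-yl)cyclopentane-1-carbaldehyde
Product: 15 1-{(1S,2S,3R)-2-[(1S)-1-(tert-butyldimethylsilyloxy)-3-methylbut-3-en-1-yl]-3-hydroxy-1-methyl-3-(propan-2-yl)cyclopentyl}prop-2-en-1-ol (both C1 epimers)
Conditions: vinylmagnesium bromide (excess), THF, −78 to 0 °C
Reagents that add atoms: vinylmagnesium bromide, C=C[Mg]Br
Why: Grignard 1,2-addition to a non-enolisable α-quaternary aldehyde, with one extra equivalent consumed by the C10 hydroxyl. No selectivity is required because C1 is reset in steps 11 and 12.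

Step 11
Reactants: 15 1-{(1S,2S,3R)-2-[(1S)-1-(tert-butyldimethylsilyloxy)-3-methylbut-3-en-1-yl]-3-hydroxy-1-methyl-3-(propan-2-yl)cyclopentyl}prop-2-en-1-ol
Product: 16 1-{(1S,2S,3R)-2-[(1S)-1-(tert-butyldimethylsilyloxy)-3-methylbut-3-en-1-yl]-3-hydroxy-1-methyl-3-(propan-2-yl)cyclopentyl}prop-2-en-1-one
Conditions: Dess–Martin periodinane, CH2Cl2, 0 °C
Reagents that add atoms: none
Why: Dess–Martin oxidation converges both C1 epimers on one enone under non-basic conditions that spare the vinyl ketone.

Step 12
Reactants: 16 1-{(1S,2S,3R)-2-[(1S)-1-(tert-butyldimethylsilyloxy)-3-methylbut-3-en-1-yl]-3-hydroxy-1-methyl-3-(propan-2-yl)cyclopentyl}prop-2-en-1-one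
Product: 17 (1R)-1-{(1S,2S,3R)-2-[(1S)-1-(tert-butyldimethylsilyloxy)-3-methylbut-3-en-1-yl]-3-hydroxy-1-methyl-3-(propan-2-yl)cyclopentyl}prop-2-en-1-ol
Conditions: (S)-2-methyl-CBS-oxazaborolidine, catecholborane, toluene, −78 °C
Reagents that add atoms: none
Why: Corey–Bakshi–Shibata reduction: the catalyst binds the carbonyl lone pair on the side of the small vinyl group, away from the quaternary C7, so the (S)-catalyst is expected to give 1R, and the Felkin–Anh preference for hydride addition points the same way. Catecholborane at −78 °C gives 1,2-reduction and does not hydroborate the 1,1-disubstituted alkene.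

Step 13
Reactants: 17 (1R)-1-{(1S,2S,3R)-2-[(1S)-1-(tert-butyldimethylsilyloxy)-3-methylbut-3-en-1-yl]-3-hydroxy-1-methyl-3-(propan-2-yl)cyclopentyl}prop-2-en-1-ol
Product: 18 (3R,3aS,4S,8R,8aS)-4-(tert-butyldimethylsilyloxy)-6,8a-dimethyl-3-(propan-2-yl)-1,2,3,3a,4,5,8,8a-octahydroazulene-3,8-diol
Conditions: second-generation Grubbs catalyst RuCl2(=CHPh)(H2IMes)(PCy3) (cat.), CH2Cl2 (high dilution), 40 °C
Reagents that add atoms: none
Why: Ring-closing metathesis: the ruthenium carbene forms at the monosubstituted alkene next to the free allylic hydroxyl and closes onto the 1,1-disubstituted alkene with loss of ethene, giving the ring-enforced cis trisubstituted C2=C3 bond. The two arms are trans on the cyclopentane, which accommodates the trans-fused seven-membered ring, and no stereocentre is touched.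

Step 14
Reactants: 18 (3R,3aS,4S,8R,8aS)-4-(tert-butyldimethylsilyloxy)-6,8a-dimethyl-3-(propan-2-yl)-1,2,3,3a,4,5,8,8a-octahydroazulene-3,8-diol, 19 angelic acid [(2Z)-2-methylbut-2-enoic acid]
Product: 21 (3R,3aS,4S,8R,8aS)-4-(tert-butyldimethylsilyloxy)-3-hydroxy-6,8a-dimethyl-3-(propan-2-yl)-1,2,3,3a,4,5,8,8a-octahydroazulen-8-yl (2Z)-2-methylbut-2-enoate, via angelic 2,4,6-trichlorobenzoic anhydride 20 (not isolated)
Conditions: 19, 2,4,6-trichlorobenzoyl chloride, Et3N, toluene, rt; then 18, 80 °C
Reagents that add atoms: none
Why: Yamaguchi-type esterification through mixed anhydride 20 without a nucleophilic pyridine catalyst, the protocol known to transfer the angeloyl group with little Z to E isomerisation. Only the secondary allylic C1 hydroxyl reacts; the tertiary C10 hydroxyl is too hindered.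

Step 15
Reactants: 21 (3R,3aS,4S,8R,8aS)-4-(tert-butyldimethylsilyloxy)-3-hydroxy-6,8a-dimethyl-3-(propan-2-yl)-1,2,3,3a,4,5,8,8a-octahydroazulen-8-yl (2Z)-2-methylbut-2-enoate
Product: 22 (3R,3aS,4S,8R,8aS)-3,4-dihydroxy-6,8a-dimethyl-3-(propan-2-yl)-1,2,3,3a,4,5,8,8a-octahydroazulen-8-yl (2Z)-2-methylbut-2-enoate
Conditions: HF·pyridine, pyridine, THF, 0 °C to rt
Reagents that add atoms: none
Why: Buffered fluoride desilylation; the weakly acidic, non-nucleophilic medium neither hydrolyses nor isomerises the angelate and does not ionise the allylic ester or the tertiary alcohol.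

Step 16
Reactants: 22 (3R,3aS,4S,8R,8aS)-3,4-dihydroxy-6,8a-dimethyl-3-(propan-2-yl)-1,2,3,3a,4,5,8,8a-octahydroazulen-8-yl (2Z)-2-methylbut-2-enoate, 23 3,4-dimethoxybenzoyl chloride
Product: 24 (3R,3aS,4S,8R,8aS)-3-hydroxy-6,8a-dimethyl-8-{[(2Z)-2-methylbut-2-enoyl]oxy}-3-(propan-2-yl)-1,2,3,3a,4,5,8,8a-octahydroazulen-4-yl 3,4-dimethoxybenzoate
Conditions: DMAP, Et3N, CH2Cl2, rt
Reagents that add atoms: none
Why: Acyl chloride acylation of the secondary C5 hydroxyl under nucleophilic catalysis at room temperature; the tertiary C10 hydroxyl does not react and the finished angelate is stable to amine bases at this temperature.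

## Compound list

1 | cyclopentane-1,3-dione | O=C1CCC(=O)C1 | starting material
2 | 3-bromocyclopent-2-en-1-one | O=C1C=C(Br)CC1 | intermediate
3 | (tributylstannyl)methanol | OC[Sn](CCCC)(CCCC)CCCC | starting material
4 | 3-(hydroxymethyl)cyclopent-2-en-1-one | O=C1C=C(CO)CC1 | intermediate
5 | 3-[(triethylsilyloxy)methyl]cyclopent-2-en-1-one | O=C1C=C(CO[Si](CC)(CC)CC)CC1 | intermediate
6 | 3-methylbut-3-en-1-ol | CC(=C)CCO | starting material
7 | 3-methylbut-3-enal | O=CCC(C)=C | intermediate
8 | trimethylaluminium | C[Al](C)C | starting material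
9 | dimethylaluminium (3S)-3-methyl-3-[(triethylsilyloxy)methyl]cyclopent-1-en-1-olate | C[Al](C)OC1=C[C@@](C)(CO[Si](CC)(CC)CC)CC1 | intermediate
10 | (2S,3S)-2-[(1S)-1-hydroxy-3-methylbut-3-en-1-yl]-3-methyl-3-[(triethylsilyloxy)methyl]cyclopentan-1-one | CC[Si](CC)(CC)OC[C@@]1(C)CCC(=O)[C@@H]1[C@@H](O)CC(C)=C | intermediate
11 | (2S,3S)-2-[(1S)-1-(tert-butyldimethylsilyloxy)-3-methylbut-3-en-1-yl]-3-methyl-3-[(triethylsilyloxy)methyl]cyclopentan-1-one | CC[Si](CC)(CC)OC[C@@]1(C)CCC(=O)[C@@H]1[C@@H](O[Si](C)(C)C(C)(C)C)CC(C)=C | intermediate
12 | (1R,2S,3S)-2-[(1S)-1-(tert-butyldimethylsilyloxy)-3-methylbut-3-en-1-yl]-3-methyl-1-(propan-2-yl)-3-[(triethylsilyloxy)methyl]cyclopentan-1-ol | CC[Si](CC)(CC)OC[C@@]1(C)CC[C@@](O)(C(C)C)[C@@H]1[C@@H](O[Si](C)(C)C(C)(C)C)CC(C)=C | intermediate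
13 | (1R,2S,3S)-2-[(1S)-1-(tert-butyldimethylsilyloxy)-3-methylbut-3-en-1-yl]-3-(hydroxymethyl)-3-methyl-1-(propan-2-yl)cyclopentan-1-ol | OC[C@@]1(C)CC[C@@](O)(C(C)C)[C@@H]1[C@@H](O[Si](C)(C)C(C)(C)C)CC(C)=C | intermediate
14 | (1S,2S,3R)-2-[(1S)-1-(tert-butyldimethylsilyloxy)-3-methylbut-3-en-1-yl]-3-hydroxy-1-methyl-3-(propan-2-yl)cyclopentane-1-carbaldehyde | O=C[C@@]1(C)CC[C@@](O)(C(C)C)[C@@H]1[C@@H](O[Si](C)(C)C(C)(C)C)CC(C)=C | intermediate
15 | 1-{(1S,2S,3R)-2-[(1S)-1-(tert-butyldimethylsilyloxy)-3-methylbut-3-en-1-yl]-3-hydroxy-1-methyl-3-(propan-2-yl)cyclopentyl}prop-2-en-1-ol, both C1 epimers | C=CC(O)[C@@]1(C)CC[C@@](O)(C(C)C)[C@@H]1[C@@H](O[Si](C)(C)C(C)(C)C)CC(C)=C | intermediate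
16 | 1-{(1S,2S,3R)-2-[(1S)-1-(tert-butyldimethylsilyloxy)-3-methylbut-3-en-1-yl]-3-hydroxy-1-methyl-3-(propan-2-yl)cyclopentyl}prop-2-en-1-one | C=CC(=O)[C@@]1(C)CC[C@@](O)(C(C)C)[C@@H]1[C@@H](O[Si](C)(C)C(C)(C)C)CC(C)=C | intermediate
17 | (1R)-1-{(1S,2S,3R)-2-[(1S)-1-(tert-butyldimethylsilyloxy)-3-methylbut-3-en-1-yl]-3-hydroxy-1-methyl-3-(propan-2-yl)cyclopentyl}prop-2-en-1-ol | C=C[C@@H](O)[C@@]1(C)CC[C@@](O)(C(C)C)[C@@H]1[C@@H](O[Si](C)(C)C(C)(C)C)CC(C)=C | intermediate
18 | (3R,3aS,4S,8R,8aS)-4-(tert-butyldimethylsilyloxy)-6,8a-dimethyl-3-(propan-2-yl)-1,2,3,3a,4,5,8,8a-octahydroazulene-3,8-diol | O[C@@H]1C=C(C)C[C@H](O[Si](C)(C)C(C)(C)C)[C@@H]2[C@]1(C)CC[C@@]2(O)C(C)C | intermediate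
19 | angelic acid, (2Z)-2-methylbut-2-enoic acid | C/C=C(/C)C(=O)O | starting material
20 | angelic 2,4,6-trichlorobenzoic anhydride | C/C=C(/C)C(=O)OC(=O)c1c(Cl)cc(Cl)cc1Cl | intermediate
21 | (3R,3aS,4S,8R,8aS)-4-(tert-butyldimethylsilyloxy)-3-hydroxy-6,8a-dimethyl-3-(propan-2-yl)-1,2,3,3a,4,5,8,8a-octahydroazulen-8-yl (2Z)-2-methylbut-2-enoate | C/C=C(/C)C(=O)O[C@@H]1C=C(C)C[C@H](O[Si](C)(C)C(C)(C)C)[C@@H]2[C@]1(C)CC[C@@]2(O)C(C)C | intermediate
22 | (3R,3aS,4S,8R,8aS)-3,4-dihydroxy-6,8a-dimethyl-3-(propan-2-yl)-1,2,3,3a,4,5,8,8a-octahydroazulen-8-yl (2Z)-2-methylbut-2-enoate | C/C=C(/C)C(=O)O[C@@H]1C=C(C)C[C@H](O)[C@@H]2[C@]1(C)CC[C@@]2(O)C(C)C | intermediate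
23 | 3,4-dimethoxybenzoyl chloride | COc1ccc(cc1OC)C(Cl)=O | starting material
24 | (3R,3aS,4S,8R,8aS)-3-hydroxy-6,8a-dimethyl-8-{[(2Z)-2-methylbut-2-enoyl]oxy}-3-(propan-2-yl)-1,2,3,3a,4,5,8,8a-octahydroazulen-4-yl 3,4-dimethoxybenzoate | C/C=C(/C)C(=O)O[C@@H]1C=C(C)C[C@H](OC(=O)c2ccc(OC)c(OC)c2)[C@@H]2[C@]1(C)CC[C@@]2(O)C(C)C | target

## Step count and least certain steps

Total: 16 steps. Longest linear sequence: 15 steps (steps 1–3 and 5–16); step 4 is a one-step branch.

**Step 5 (key step).** Three things can go wrong. Face selection in the methyl transfer may be insufficient, because five-membered enones are flat and the allylic silyloxy group is new to the catalyst. The aldol may also take place on the enolate face syn to CH2OSiEt3, because the size difference to methyl is moderate. Finally, 7 may be lost by isomerisation into conjugation or by methyl transfer from residual Me3Al. Fallback: separate the two events. Starting from 5 and 8, the conjugate addition is run alone and enolate 9 is silylated with Me3SiCl/Et3N to give the isolable (S)-trimethyl({3-methyl-3-[(triethylsilyloxy)methyl]cyclopent-1-en-1-yl}oxy)silane F1, on which the enantiomeric purity can be checked. F1 is cleaved with MeLi in THF to the lithium enolate, exchanged to the zinc enolate with ZnCl2, and combined with 7 at −78 °C. This is a closed-transition-state aldol free of copper and Me3Al, and it rejoins the route at 10.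

**Step 7.** The isopropyl reagent may transfer hydride or enolise the ketone instead of adding, because the carbonyl is shielded by the silylated C5 branch and the quaternary C7; face selection could also erode. Fallback: change the substrate and the order. Starting from 10, the addition is run on the unprotected aldol with excess i-PrMgCl/CeCl3 at −78 °C, where the C5 alkoxide is small, activates the carbonyl by chelation and cannot be eliminated. This gives the diol (1R,2S,3S)-2-[(1S)-1-hydroxy-3-methylbut-3-en-1-yl]-3-methyl-1-(propan-2-yl)-3-[(triethylsilyloxy)methyl]cyclopentan-1-ol F2. Selective silylation of its secondary hydroxyl with TBSOTf/2,6-lutidine rejoins the route at 12.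

**Step 12.** The catalyst may fail to distinguish vinyl from the quaternary substituent, or substrate and reagent preference may not coincide as predicted; conjugate reduction is a minor risk. Fallback: set C1 on an ynone, where reagent control is most dependable. Starting from 14, lithium (trimethylsilyl)acetylide in THF at −78 °C gives the propargylic alcohols F3 (both C1 epimers). Dess–Martin oxidation gives the trimethylsilyl ynone F4. Noyori-type transfer hydrogenation with RuCl(p-cymene)(TsDPEN) in 2-propanol, using the catalyst antipode that gives the C1 configuration of 17, gives the trimethylsilyl propargylic alcohol F5. K2CO3 in MeOH gives the terminal alkyne F6. Semihydrogenation over Lindlar catalyst (Pd on CaCO3 poisoned with Pb(OAc)2, quinoline, H2) rejoins the route at 17.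

**Step 13.** Ruthenium hydride species may isomerise the free allylic alcohol to the ethyl ketone, and the diene may oligomerise through its monosubstituted alkene if closure onto the 1,1-disubstituted alkene is slow. Fallback: change the order. Starting from 17, the C1 hydroxyl is angeloylated first (19, 2,4,6-trichlorobenzoyl chloride, Et3N, toluene, 80 °C) to give the diene angelate (1R)-1-{(1S,2S,3R)-2-[(1S)-1-(tert-butyldimethylsilyloxy)-3-methylbut-3-en-1-yl]-3-hydroxy-1-methyl-3-(propan-2-yl)cyclopentyl}prop-2-en-1-yl (2Z)-2-methylbut-2-enoate F7. The allylic ester cannot isomerise to a ketone and its trisubstituted conjugated alkene is inert to the catalyst. Ring-closing metathesis with the same second-generation Grubbs catalyst then rejoins the route at 21.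

**Step 14.** The activated angeloyl unit may isomerise from Z to E before it is transferred, or acyl transfer to the hindered C1 hydroxyl next to the quaternary centre may be too slow. Fallback: build the Z alkene on the ester. Starting from 18, the C1 hydroxyl is acylated with 2-[bis(2,2,2-trifluoroethoxy)phosphoryl]propanoic acid (DCC, DMAP, CH2Cl2) to give the phosphonate ester F8. Still–Gennari olefination of F8 with acetaldehyde (KHMDS, 18-crown-6, THF, −78 °C) gives the Z enoate and rejoins the route at 21.

## Further compounds

F1 | step 5 | (S)-trimethyl({3-methyl-3-[(triethylsilyloxy)methyl]cyclopent-1-en-1-yl}oxy)silane | C[Si](C)(C)OC1=C[C@@](C)(CO[Si](CC)(CC)CC)CC1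
F2 | step 7 | (1R,2S,3S)-2-[(1S)-1-hydroxy-3-methylbut-3-en-1-yl]-3-methyl-1-(propan-2-yl)-3-[(triethylsilyloxy)methyl]cyclopentan-1-ol | CC[Si](CC)(CC)OC[C@@]1(C)CC[C@@](O)(C(C)C)[C@@H]1[C@@H](O)CC(C)=C
F3 | step 12 | 1-{(1S,2S,3R)-2-[(1S)-1-(tert-butyldimethylsilyloxy)-3-methylbut-3-en-1-yl]-3-hydroxy-1-methyl-3-(propan-2-yl)cyclopentyl}-3-(trimethylsilyl)prop-2-yn-1-ol, both C1 epimers | C[Si](C)(C)C#CC(O)[C@@]1(C)CC[C@@](O)(C(C)C)[C@@H]1[C@@H](O[Si](C)(C)C(C)(C)C)CC(C)=C
F4 | step 12 | 1-{(1S,2S,3R)-2-[(1S)-1-(tert-butyldimethylsilyloxy)-3-methylbut-3-en-1-yl]-3-hydroxy-1-methyl-3-(propan-2-yl)cyclopentyl}-3-(trimethylsilyl)prop-2-yn-1-one | C[Si](C)(C)C#CC(=O)[C@@]1(C)CC[C@@](O)(C(C)C)[C@@H]1[C@@H](O[Si](C)(C)C(C)(C)C)CC(C)=C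
F5 | step 12 | trimethylsilyl propargylic alcohol of F3 as the single C1 epimer configured as in 17 | C[Si](C)(C)C#C[C@@H](O)[C@@]1(C)CC[C@@](O)(C(C)C)[C@@H]1[C@@H](O[Si](C)(C)C(C)(C)C)CC(C)=C
F6 | step 12 | (1R)-1-{(1S,2S,3R)-2-[(1S)-1-(tert-butyldimethylsilyloxy)-3-methylbut-3-en-1-yl]-3-hydroxy-1-methyl-3-(propan-2-yl)cyclopentyl}prop-2-yn-1-ol | C#C[C@@H](O)[C@@]1(C)CC[C@@](O)(C(C)C)[C@@H]1[C@@H](O[Si](C)(C)C(C)(C)C)CC(C)=C
F7 | step 13 | (1R)-1-{(1S,2S,3R)-2-[(1S)-1-(tert-butyldimethylsilyloxy)-3-methylbut-3-en-1-yl]-3-hydroxy-1-methyl-3-(propan-2-yl)cyclopentyl}prop-2-en-1-yl (2Z)-2-methylbut-2-enoate | C/C=C(/C)C(=O)O[C@H](C=C)[C@@]1(C)CC[C@@](O)(C(C)C)[C@@H]1[C@@H](O[Si](C)(C)C(C)(C)C)CC(C)=C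
F8 | step 14 | C1 2-[bis(2,2,2-trifluoroethoxy)phosphoryl]propanoate of 18, both epimers at the phosphonate carbon | CC(C(=O)O[C@@H]1C=C(C)C[C@H](O[Si](C)(C)C(C)(C)C)[C@@H]2[C@]1(C)CC[C@@]2(O)C(C)C)P(=O)(OCC(F)(F)F)OCC(F)(F)F
A1 | alternative 1 | (3R,3aS,4S,8R,8aS)-3,8-dihydroxy-6,8a-dimethyl-3-(propan-2-yl)-1,2,3,3a,4,5,8,8a-octahydroazulen-4-yl 3,4-dimethoxybenzoate | O[C@@H]1C=C(C)C[C@H](OC(=O)c2ccc(OC)c(OC)c2)[C@@H]3[C@]1(C)CC[C@@]3(O)C(C)C
A2 | alternative 1 | open-chain iodo aldehyde: C1 formyl group on C7, (Z)-iodoalkene at C2, C5 veratrate, C5, C6, C7 and C10 configured as in 24 | O=C[C@@]1(C)CC[C@@](O)(C(C)C)[C@@H]1[C@@H](OC(=O)c1ccc(OC)c(OC)c1)C/C(C)=C\I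
A3 | alternative 2 | trans-fused hydroazulen-5-one with C1 dioxolane and C10 triethylsilyl ether | O1CCOC12CCCC(=O)[C@@H]3[C@]2(C)CC[C@@]3(O[Si](CC)(CC)CC)C(C)C
A4 | alternative 2 | cis-fused decalin with tertiary C5 hydroxyl, C6 methanesulfonate, C1 dioxolane and C10 triethylsilyl ether | O1CCOC12CCC[C@]3(O)[C@@H](OS(C)(=O)=O)[C@](O[Si](CC)(CC)CC)(C(C)C)CC[C@]23C
A5 | alternative 2 | (S)-Wieland–Miescher ketone | C[C@]12CCC(=O)C=C1CCCC2=O
A6 | alternative 3 | trans-2-[(tert-butyldimethylsilyloxy)methyl]-3-[(4-methoxybenzyloxy)methyl]-3-methylcyclopentan-1-one, configured at C6 and C7 as in 24 | O=C1CC[C@](C)(COCc2ccc(OC)cc2)[C@H]1CO[Si](C)(C)C(C)(C)C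
A7 | alternative 3 | 2-[(tert-butyldimethylsilyloxy)methyl]-3-[(4-methoxybenzyloxy)methyl]-3-methylpent-4-enal, configured as in A6 | O=C[C@H](CO[Si](C)(C)C(C)(C)C)[C@@](C)(COCc1ccc(OC)cc1)C=C
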